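## Retrosynthetic overview

1. The flavanone rings are A (benzo), C (pyranone) and B (2-aryl). The methylcyclohexene is ring D, numbered C1 (C–CH3), C2 (alkene CH), C3 (bonded to C8 of ring A), C4 (aroyl), C5 (2,4-dihydroxyphenyl), C6 (CH2). All seven phenols travel as MOM ethers.
2. Late disconnections: the MOM ethers; the C2–aryl bond of the flavanone (asymmetric conjugate addition of boronic acid 4 to a chromone); the aroyl C–C bond at C4 of ring D (aryllithium 20 plus aldehyde 15, then oxidation).
3. Key disconnection: ring D is opened at C1=C2 (ring-closing metathesis) and, in the same flask operation, at C3–C4 (iridium/enamine allylation). This leaves aldehyde 9 and racemic aryl vinyl carbinol 13.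
4. Enabling feature: C3 of ring D is both benzylic to ring A and allylic to C1=C2, and its neighbour C4 is α to a carbonyl. C3 can therefore be the aryl-bearing terminus of an allyl-iridium electrophile and C4 an enamine carbon; the vinyl group left on C3 then lies 1,7 to the isopropenyl group on C6, so that C1=C2 closes a six-membered ring.
5. Ring order: pyranone of the chromone (bought with 10), ring D (step 9), then saturation of ring C with its stereocentre (step 14). Boronic acid 4 supplies both 2,4-dioxygenated phenyl rings.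

Key step: step 9

Remark on the chemistry: (R)-L is (R)-4-(5H-dibenzo[b,f]azepin-5-yl)dinaphtho[2,1-d:1′,2′-f][1,3,2]dioxaphosphepine and (S)-amine is (S)-2-{bis[3,5-bis(trifluoromethyl)phenyl][(trimethylsilyl)oxy]methyl}pyrrolidine.

Assumption: the catalyst antipodes in steps 4, 9 and 14 are assigned from the usual facial models of these catalyst families and would be checked on the first run; each centre is set by its own catalyst, so a wrong centre is corrected by exchanging one antipode.

## Route

Step 1
Reactants: 1 4-bromobenzene-1,3-diol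
Product: 2 1-bromo-2,4-bis(methoxymethoxy)benzene
Conditions: MOMCl, i-Pr2NEt, CH2Cl2, 0 → 25 °C
Reagents that add atoms: chloromethyl methyl ether COCCl
Why: Williamson-type O-alkylation of both phenols; MOM is chosen because it survives organolithium, rhodium and ruthenium chemistry.

Step 2
Reactants: 2 1-bromo-2,4-bis(methoxymethoxy)benzene
Product: 4 [2,4-bis(methoxymethoxy)phenyl]boronic acid, via [2,4-bis(methoxymethoxy)phenyl]lithium 3 (not isolated)
Conditions: n-BuLi, THF, −78 °C; B(Oi-Pr)3, −78 → 25 °C; then H2O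
Reagents that add atoms: triisopropyl borate CC(C)OB(OC(C)C)OC(C)C; water O
Why: Bromine–lithium exchange at −78 °C is faster than attack on the acetals, and the aryllithium is trapped by the borate (lithiation–borylation) with neutral hydrolysis.

Step 3
Reactants: 5 methyl acrylate; 6 2-methylpenta-1,4-diene
Product: 7 methyl (2E)-5-methylhexa-2,5-dienoate
Conditions: 5 (3 equiv), second-generation Hoveyda–Grubbs catalyst RuCl2(=CH-2-(i-PrO)C6H4)(H2IMes) (2 mol %), CH2Cl2, 40 °C
Reagents that add atoms: none
Why: Olefin cross-metathesis, in which only the monosubstituted alkene of 6 pairs with the acrylate (the 1,1-disubstituted alkene is inert towards the electron-poor partner) and the enoate should form as the E isomer.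

Step 4
Reactants: 7 methyl (2E)-5-methylhexa-2,5-dienoate; 4 [2,4-bis(methoxymethoxy)phenyl]boronic acid
Product: 8 methyl (3S)-3-[2,4-bis(methoxymethoxy)phenyl]-5-methylhex-5-enoate
Conditions: 4 (2.5 equiv), [Rh(OH)((R)-BINAP)]2 (3 mol % Rh), dioxane/H2O 10:1, 50 °C
Reagents that add atoms: none
Why: Hayashi–Miyaura conjugate addition, in which the aryl-rhodium species (monovalent rhodium) inserts the enoate and (R)-BINAP is the antipode expected to give the 3S ester (C5 of ring D); the neutral hydroxo-rhodium medium should avoid conjugation of the skipped diene.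

Step 5
Reactants: 8 methyl (3S)-3-[2,4-bis(methoxymethoxy)phenyl]-5-methylhex-5-enoate
Product: 9 (3S)-3-[2,4-bis(methoxymethoxy)phenyl]-5-methylhex-5-enal
Conditions: i-Bu2AlH (1.05 equiv), toluene, −78 °C; then H2O
Reagents that add atoms: none
Why: Partial ester reduction at −78 °C stops at the aluminium hemiacetal, which collapses to the aldehyde on work-up; the stereocentre is β to the carbonyl and is not touched.

Step 6
Reactants: 10 7-hydroxy-4H-chromen-4-one
Product: 11 7-hydroxy-4-oxo-4H-chromene-8-carbaldehyde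
Conditions: hexamethylenetetramine, CF3CO2H, 90 °C; then H2O, 60 °C
Reagents that add atoms: hexamethylenetetramine C1N2CN3CN1CN(C2)C3; water O
Why: Duff formylation ortho to the phenol; C8, between the 7-OH and the ring oxygen, is the position at which 7-hydroxychromones undergo electrophilic ortho substitution.

Step 7
Reactants: 11 7-hydroxy-4-oxo-4H-chromene-8-carbaldehyde
Product: 12 7-(methoxymethoxy)-4-oxo-4H-chromene-8-carbaldehyde
Conditions: MOMCl, i-Pr2NEt, CH2Cl2, 0 → 40 °C
Reagents that add atoms: chloromethyl methyl ether COCCl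
Why: O-alkylation of the hydrogen-bonded phenol as in step 1, which prevents phenoxide formation in the Grignard step.

Step 8
Reactants: 12 7-(methoxymethoxy)-4-oxo-4H-chromene-8-carbaldehyde
Product: 13 racemic 8-(1-hydroxyprop-2-en-1-yl)-7-(methoxymethoxy)-4H-chromen-4-one
Conditions: CH2=CHMgBr (1.1 equiv), THF, −78 °C; then H2O
Reagents that add atoms: vinylmagnesium bromide C=C[Mg]Br
Why: Grignard 1,2-addition to the aldehyde, which at −78 °C is far more electrophilic than the vinylogous-ester carbonyl of the chromone; the racemate is wanted because both enantiomers converge in step 9.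

Step 9
Reactants: 9 (3S)-3-[2,4-bis(methoxymethoxy)phenyl]-5-methylhex-5-enal; 13 racemic 8-(1-hydroxyprop-2-en-1-yl)-7-(methoxymethoxy)-4H-chromen-4-one
Product: 15 (1R,2S,6S)-6-[2,4-bis(methoxymethoxy)phenyl]-2-[7-(methoxymethoxy)-4-oxo-4H-chromen-8-yl]-4-methylcyclohex-3-ene-1-carbaldehyde, via open-chain allylation aldehyde 14 (not isolated)
Conditions: [Ir(cod)Cl]2 (3 mol %), (R)-L (12 mol %), (S)-amine (15 mol %), (MeO)2P(O)OH (50 mol %), ClCH2CH2Cl, 25 °C; then dilution to 0.02 M, second-generation Grubbs catalyst RuCl2(=CHPh)(PCy3)(H2IMes) (5 mol %), 45 °C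
Reagents that add atoms: none
Why: The acid promoter and the iridium–(phosphoramidite, olefin) complex ionise both enantiomers of 13 to one aryl-substituted allyl-iridium electrophile (trivalent iridium) while the silyl prolinol ether turns 9 into its E-enamine, and attack of the enamine carbon (C4) on the aryl-bearing allyl terminus (C3) gives 14; the ruthenium benzylidene added next loads on the vinyl group at C2 and closes ring D by metathesis onto the isopropenyl carbon C1 with loss of ethylene. Closest known reaction types are the stereodivergent dual iridium/amine α-allylation of linear aldehydes with aryl vinyl carbinols (2,6-dialkoxyaryl carbinols included) and the ring-closing metathesis of the resulting 1,7-dienes to 1-methylcyclohexenes, here run in one flask. The only ring closed is the six-membered ring D, by ring-closing metathesis between a monosubstituted and a 1,1-disubstituted alkene, which gives the trisubstituted C1=C2 bond with the ring-enforced Z geometry. C3 is controlled by the ligand antipode on iridium and C4 by the amine antipode (attack on the enamine face away from the diaryl(silyloxy)methyl group), each independently of the other and of the C5 centre brought in by 9; the (R)-ligand/(S)-amine pairing is the one expected to give the 3,4-cis isomer drawn and would be checked by NOE on 15. The step needs branched instead of linear allylation (secured by the iridium catalyst and the aryl group on the allyl terminus), retention of the C4 configuration (secured because the α-branched aldehyde 14 hardly re-forms an enamine) and ring closure instead of oligomerisation (secured by the 1,7 spacing of the two terminal alkenes and by dilution). The ruthenium catalyst should tolerate the protonated amine, the phosphoric acid diester, water and the aldehyde, the phosphoramidite stays bound to iridium, and the chromone C2=C3 bond, an electron-poor alkene inside a ring, should not take part.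

Step 10
Reactants: 16 benzene-1,3-diol
Product: 17 1,3-bis(methoxymethoxy)benzene
Conditions: MOMCl, i-Pr2NEt, CH2Cl2, 0 → 25 °C
Reagents that add atoms: chloromethyl methyl ether COCCl
Why: O-alkylation of both phenols; the two MOM ethers then direct the lithiations of steps 11 and 12.

Step 11
Reactants: 17 1,3-bis(methoxymethoxy)benzene
Product: 19 1,3-bis(methoxymethoxy)-2-(3-methylbut-2-en-1-yl)benzene, via [2,6-bis(methoxymethoxy)phenyl]lithium 18 (not isolated)
Conditions: n-BuLi, THF, 0 → 25 °C; CuBr·SMe2 (10 mol %), 1-bromo-3-methylbut-2-ene, −78 → 0 °C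
Reagents that add atoms: 1-bromo-3-methylbut-2-ene CC(C)=CCBr
Why: Directed ortho-metalation at the position between the two MOM ethers, then copper-catalysed SN2 coupling with the prenyl bromide (copper suppresses SN2′ attack).

Step 12
Reactants: 19 1,3-bis(methoxymethoxy)-2-(3-methylbut-2-en-1-yl)benzene; 15 (1R,2S,6S)-6-[2,4-bis(methoxymethoxy)phenyl]-2-[7-(methoxymethoxy)-4-oxo-4H-chromen-8-yl]-4-methylcyclohex-3-ene-1-carbaldehyde
Product: 21 [2,4-bis(methoxymethoxy)-3-(3-methylbut-2-en-1-yl)phenyl]{(1R,2S,6S)-6-[2,4-bis(methoxymethoxy)phenyl]-2-[7-(methoxymethoxy)-4-oxo-4H-chromen-8-yl]-4-methylcyclohex-3-en-1-yl}methanol (both carbinol epimers), via prenylated aryllithium 20 (not isolated)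
Conditions: 19 (1.3 equiv), n-BuLi, TMEDA, THF, −20 °C; then 15, −78 °C; then H2O
Reagents that add atoms: none
Why: A second directed ortho-metalation of 19 next to a MOM ether gives 20, whose 1,2-addition to the aldehyde at −78 °C should outrun both α-deprotonation at C4 of ring D and attack on the chromone carbonyl; the new carbinol centre is removed in step 13.

Step 13
Reactants: 21 the carbinol of step 12
Product: 22 8-[(1S,5S,6R)-6-[2,4-bis(methoxymethoxy)-3-(3-methylbut-2-en-1-yl)benzoyl]-5-[2,4-bis(methoxymethoxy)phenyl]-3-methylcyclohex-2-en-1-yl]-7-(methoxymethoxy)-4H-chromen-4-one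
Conditions: Dess–Martin periodinane, CH2Cl2, 0 → 25 °C
Reagents that add atoms: none
Why: Dess–Martin oxidation of the secondary benzylic alcohol under neutral conditions, which should leave the adjacent C4 stereocentre, the alkenes and the acetals alone.

Step 14
Reactants: 22 the chromone ketone of step 13; 4 [2,4-bis(methoxymethoxy)phenyl]boronic acid
Product: 23 (2S)-8-[(1S,5S,6R)-6-[2,4-bis(methoxymethoxy)-3-(3-methylbut-2-en-1-yl)benzoyl]-5-[2,4-bis(methoxymethoxy)phenyl]-3-methylcyclohex-2-en-1-yl]-2-[2,4-bis(methoxymethoxy)phenyl]-7-(methoxymethoxy)-2,3-dihydro-4H-chromen-4-one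
Conditions: 4 (3 equiv), Pd(OCOCF3)2 (10 mol %), (R)-4-tert-butyl-2-(pyridin-2-yl)-4,5-dihydrooxazole (12 mol %), NH4PF6 (30 mol %), H2O (5 equiv), ClCH2CH2Cl, 60 °C
Reagents that add atoms: none
Why: Conjugate addition of a cationic aryl-palladium species (divalent palladium) to C2 of the chromone, then protonation of the palladium enolate; the pyridine–oxazoline ligand sets C2 (the (R)-ligand is the antipode expected to give 2S), and the base-free medium protects C4 of ring D and keeps the flavanone from reopening.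

Step 15
Reactants: 23 the heptakis(methoxymethyl) ether of step 14
Product: 24 (2S)-8-[(1S,5S,6R)-6-[2,4-dihydroxy-3-(3-methylbut-2-en-1-yl)benzoyl]-5-(2,4-dihydroxyphenyl)-3-methylcyclohex-2-en-1-yl]-2-(2,4-dihydroxyphenyl)-7-hydroxy-2,3-dihydro-4H-chromen-4-one
Conditions: Me2BBr (20 equiv), CH2Cl2, −78 °C; then NaHCO3 (aq)/THF, −78 → 0 °C
Reagents that add atoms: none
Why: Bromodimethylborane cleaves aryl MOM acetals at −78 °C through bromomethyl ethers that the bicarbonate work-up hydrolyses, a cold non-protic method chosen to spare the prenyl group, the enolisable C4 centre and the C2–O bond of the flavanone.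

## Compound list

1 | 4-bromobenzene-1,3-diol | Oc1ccc(Br)c(O)c1 | starting material
2 | 1-bromo-2,4-bis(methoxymethoxy)benzene | COCOc1ccc(Br)c(OCOC)c1 | intermediate
3 | [2,4-bis(methoxymethoxy)phenyl]lithium | [Li]c1ccc(OCOC)cc1OCOC | intermediate (not isolated)
4 | [2,4-bis(methoxymethoxy)phenyl]boronic acid | OB(O)c1ccc(OCOC)cc1OCOC | intermediate
5 | methyl acrylate | C=CC(=O)OC | starting material
6 | 2-methylpenta-1,4-diene | C=CCC(C)=C | starting material
7 | methyl (2E)-5-methylhexa-2,5-dienoate | COC(=O)/C=C/CC(C)=C | intermediate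
8 | methyl (3S)-3-[2,4-bis(methoxymethoxy)phenyl]-5-methylhex-5-enoate | COC(=O)C[C@@H](c1ccc(OCOC)cc1OCOC)CC(C)=C | intermediate
9 | (3S)-3-[2,4-bis(methoxymethoxy)phenyl]-5-methylhex-5-enal | O=CC[C@@H](c1ccc(OCOC)cc1OCOC)CC(C)=C | intermediate
10 | 7-hydroxy-4H-chromen-4-one | O=c1ccoc2cc(O)ccc12 | starting material
11 | 7-hydroxy-4-oxo-4H-chromene-8-carbaldehyde | O=Cc1c(O)ccc2c1occc2=O | intermediate
12 | 7-(methoxymethoxy)-4-oxo-4H-chromene-8-carbaldehyde | O=Cc1c(OCOC)ccc2c1occc2=O | intermediate
13 | racemic 8-(1-hydroxyprop-2-en-1-yl)-7-(methoxymethoxy)-4H-chromen-4-one | C=CC(O)c1c(OCOC)ccc2c1occc2=O | intermediate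
14 | (2R,3S)-2-[(1S)-1-[2,4-bis(methoxymethoxy)phenyl]-3-methylbut-3-en-1-yl]-3-[7-(methoxymethoxy)-4-oxo-4H-chromen-8-yl]pent-4-enal | O=C[C@H]([C@@H](c1ccc(OCOC)cc1OCOC)CC(C)=C)[C@@H](c1c(OCOC)ccc2c1occc2=O)C=C | intermediate (not isolated)
15 | (1R,2S,6S)-6-[2,4-bis(methoxymethoxy)phenyl]-2-[7-(methoxymethoxy)-4-oxo-4H-chromen-8-yl]-4-methylcyclohex-3-ene-1-carbaldehyde | O=C[C@H]1[C@@H](c2c(OCOC)ccc3c2occc3=O)C=C(C)C[C@@H]1c1ccc(OCOC)cc1OCOC | intermediate
16 | benzene-1,3-diol | Oc1cccc(O)c1 | starting material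
17 | 1,3-bis(methoxymethoxy)benzene | COCOc1cccc(OCOC)c1 | intermediate
18 | [2,6-bis(methoxymethoxy)phenyl]lithium | [Li]c1c(OCOC)cccc1OCOC | intermediate (not isolated)
19 | 1,3-bis(methoxymethoxy)-2-(3-methylbut-2-en-1-yl)benzene | CC(C)=CCc1c(OCOC)cccc1OCOC | intermediate
20 | [2,4-bis(methoxymethoxy)-3-(3-methylbut-2-en-1-yl)phenyl]lithium | [Li]c1ccc(OCOC)c(CC=C(C)C)c1OCOC | intermediate (not isolated)
21 | [2,4-bis(methoxymethoxy)-3-(3-methylbut-2-en-1-yl)phenyl]{(1R,2S,6S)-6-[2,4-bis(methoxymethoxy)phenyl]-2-[7-(methoxymethoxy)-4-oxo-4H-chromen-8-yl]-4-methylcyclohex-3-en-1-yl}methanol, both carbinol epimers | CC(C)=CCc1c(OCOC)ccc(C(O)[C@H]2[C@@H](c3c(OCOC)ccc4c3occc4=O)C=C(C)C[C@@H]2c2ccc(OCOC)cc2OCOC)c1OCOC | intermediate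
22 | 8-[(1S,5S,6R)-6-[2,4-bis(methoxymethoxy)-3-(3-methylbut-2-en-1-yl)benzoyl]-5-[2,4-bis(methoxymethoxy)phenyl]-3-methylcyclohex-2-en-1-yl]-7-(methoxymethoxy)-4H-chromen-4-one | CC(C)=CCc1c(OCOC)ccc(C(=O)[C@H]2[C@@H](c3c(OCOC)ccc4c3occc4=O)C=C(C)C[C@@H]2c2ccc(OCOC)cc2OCOC)c1OCOC | intermediate
23 | (2S)-8-[(1S,5S,6R)-6-[2,4-bis(methoxymethoxy)-3-(3-methylbut-2-en-1-yl)benzoyl]-5-[2,4-bis(methoxymethoxy)phenyl]-3-methylcyclohex-2-en-1-yl]-2-[2,4-bis(methoxymethoxy)phenyl]-7-(methoxymethoxy)-2,3-dihydro-4H-chromen-4-one | CC(C)=CCc1c(OCOC)ccc(C(=O)[C@H]2[C@@H](c3c(OCOC)ccc4c3O[C@H](c3ccc(OCOC)cc3OCOC)CC4=O)C=C(C)C[C@@H]2c2ccc(OCOC)cc2OCOC)c1OCOC | intermediate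
24 | (2S)-8-[(1S,5S,6R)-6-[2,4-dihydroxy-3-(3-methylbut-2-en-1-yl)benzoyl]-5-(2,4-dihydroxyphenyl)-3-methylcyclohex-2-en-1-yl]-2-(2,4-dihydroxyphenyl)-7-hydroxy-2,3-dihydro-4H-chromen-4-one | CC(C)=CCc1c(O)ccc(C(=O)[C@H]2[C@@H](c3c(O)ccc4c3O[C@H](c3ccc(O)cc3O)CC4=O)C=C(C)C[C@@H]2c2ccc(O)cc2O)c1O | target

## Step count and risks

Total step count: 15. Longest linear sequence: 9 steps (1 → 2 → 4 → 8 → 9 → 15 → 21 → 22 → 23 → 24, that is steps 1, 2, 4, 5, 9, 12, 13, 14, 15).

The three steps most likely to fail:

Step 9. The ruthenium alkylidene may be deactivated in the unpurified mixture (amine, cyclooctadiene released from iridium), so that ring closure stalls; or a mismatch between the catalyst pair and the C5 centre of 9 may lower the diastereoselectivity of the allylation. The fallback sets out from 9 and 13 and comes back to the route at 22. The iridium/amine allylation is run alone and the open-chain aldehyde 14 is isolated and purified. Aryllithium 20 is added at −78 °C to give the open-chain dienyl carbinol F1, and Dess–Martin oxidation gives the open-chain dienyl ketone F2. Ring D is then closed on F2 by ring-closing metathesis with the second-generation Hoveyda–Grubbs catalyst RuCl2(=CH-2-(i-PrO)C6H4)(H2IMes) in toluene at 60 °C. The ring closure then takes place on a substrate free of amine and iridium and without an enolisable aldehyde, and gives ketone 22 directly, bypassing 15 and 21.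

Step 14. Facial selectivity at C2 may be poor on the crowded 8-substituted chromone, and protodeboronation of the electron-rich boronic acid competes. The fallback sets out from 22 and comes back at 23. The aryl group is added without chiral control (Pd(OCOCF3)2, 2,2′-bipyridine, 4 in portions, aqueous ClCH2CH2Cl, 60 °C), which should give 23 together with its C2 epimer, the (2R)-flavanone F3. Because the three stereocentres of ring D are already fixed, 23 and F3 are diastereomers and are separated by preparative HPLC.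

Step 15. During cleavage of seven acetals the flavanone may open and re-close (loss of the C2 configuration), a freed phenol may add to the prenyl group or to the ring-D ketone, or cleavage may stay incomplete. The fallback sets out from 22 and 1 and comes back at 24; it exchanges the protecting groups before the C2 stereocentre exists. Me2BBr at −78 °C on 22 gives the pentaphenol chromone F4, and TBSCl/imidazole in DMF gives the pentakis(silyl ether) chromone F5. Bromide 1 is silylated (TBSCl, imidazole) to the bis(silyl ether) bromide F6 and borylated (B2pin2, PdCl2(dppf), KOAc, dioxane, 80 °C) to the pinacol boronate F7. The palladium/pyridine–oxazoline addition of step 14, run with F7 on F5, gives the heptakis(silyl ether) flavanone F8. HF·pyridine in THF/pyridine at 0 °C then releases 24 under buffered, non-basic conditions.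

Further compounds
F1 | step 9 | (2R,3S)-1-[2,4-bis(methoxymethoxy)-3-(3-methylbut-2-en-1-yl)phenyl]-2-[(1S)-1-[2,4-bis(methoxymethoxy)phenyl]-3-methylbut-3-en-1-yl]-3-[7-(methoxymethoxy)-4-oxo-4H-chromen-8-yl]pent-4-en-1-ol, both carbinol epimers | CC(C)=CCc1c(OCOC)ccc(C(O)[C@H]([C@@H](c2ccc(OCOC)cc2OCOC)CC(C)=C)[C@@H](c2c(OCOC)ccc3c2occc3=O)C=C)c1OCOC
F2 | step 9 | (2R,3S)-1-[2,4-bis(methoxymethoxy)-3-(3-methylbut-2-en-1-yl)phenyl]-2-[(1S)-1-[2,4-bis(methoxymethoxy)phenyl]-3-methylbut-3-en-1-yl]-3-[7-(methoxymethoxy)-4-oxo-4H-chromen-8-yl]pent-4-en-1-one | CC(C)=CCc1c(OCOC)ccc(C(=O)[C@H]([C@@H](c2ccc(OCOC)cc2OCOC)CC(C)=C)[C@@H](c2c(OCOC)ccc3c2occc3=O)C=C)c1OCOC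
F3 | step 14 | (2R)-8-[(1S,5S,6R)-6-[2,4-bis(methoxymethoxy)-3-(3-methylbut-2-en-1-yl)benzoyl]-5-[2,4-bis(methoxymethoxy)phenyl]-3-methylcyclohex-2-en-1-yl]-2-[2,4-bis(methoxymethoxy)phenyl]-7-(methoxymethoxy)-2,3-dihydro-4H-chromen-4-one | CC(C)=CCc1c(OCOC)ccc(C(=O)[C@H]2[C@@H](c3c(OCOC)ccc4c3O[C@@H](c3ccc(OCOC)cc3OCOC)CC4=O)C=C(C)C[C@@H]2c2ccc(OCOC)cc2OCOC)c1OCOC
F4 | step 15 | 8-[(1S,5S,6R)-6-[2,4-dihydroxy-3-(3-methylbut-2-en-1-yl)benzoyl]-5-(2,4-dihydroxyphenyl)-3-methylcyclohex-2-en-1-yl]-7-hydroxy-4H-chromen-4-one | CC(C)=CCc1c(O)ccc(C(=O)[C@H]2[C@@H](c3c(O)ccc4c3occc4=O)C=C(C)C[C@@H]2c2ccc(O)cc2O)c1O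
F5 | step 15 | pentakis(tert-butyldimethylsilyl) ether of F4 | CC(C)=CCc1c(O[Si](C)(C)C(C)(C)C)ccc(C(=O)[C@H]2[C@@H](c3c(O[Si](C)(C)C(C)(C)C)ccc4c3occc4=O)C=C(C)C[C@@H]2c2ccc(O[Si](C)(C)C(C)(C)C)cc2O[Si](C)(C)C(C)(C)C)c1O[Si](C)(C)C(C)(C)C
F6 | step 15 | 1-bromo-2,4-bis(tert-butyldimethylsilyloxy)benzene | CC(C)(C)[Si](C)(C)Oc1ccc(Br)c(O[Si](C)(C)C(C)(C)C)c1
F7 | step 15 | 2-[2,4-bis(tert-butyldimethylsilyloxy)phenyl]-4,4,5,5-tetramethyl-1,3,2-dioxaborolane | CC(C)(C)[Si](C)(C)Oc1ccc(B2OC(C)(C)C(C)(C)O2)c(O[Si](C)(C)C(C)(C)C)c1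
F8 | step 15 | heptakis(tert-butyldimethylsilyl) ether of 24 | CC(C)=CCc1c(O[Si](C)(C)C(C)(C)C)ccc(C(=O)[C@H]2[C@@H](c3c(O[Si](C)(C)C(C)(C)C)ccc4c3O[C@H](c3ccc(O[Si](C)(C)C(C)(C)C)cc3O[Si](C)(C)C(C)(C)C)CC4=O)C=C(C)C[C@@H]2c2ccc(O[Si](C)(C)C(C)(C)C)cc2O[Si](C)(C)C(C)(C)C)c1O[Si](C)(C)C(C)(C)C
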